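**Plan**

1. Retrosynthetic cuts, in order: the O–CH3 bond at O7; the C5–C6 bond of ring A; the C7–C8 bond (acetyl group onto a pyranone CH2OMe carbon); the O1–C2 bond of ring C; the C4–C4a bond (acyl chloride onto a β-keto ester); the bond between ring B and the alkyne carbon that becomes C2; the aryl C–I bond.
2. Forward order: ring B is bought as a tetramethoxybenzene, iodinated and coupled with propiolic acid. The derived acid chloride C-acylates a methoxy-substituted β-keto ester. Ring C (the γ-pyrone) closes first through O1–C2, the side chain is then acetylated, ring A closes last through C5–C6 and aromatizes, and one O-methylation ends the route.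
3. Feature that allows the key step: ring A (C4a, C5, C6, C7, C8, C8a) has its oxygens on the alternate carbons C5, C7 and C8a, as in a folded polyketide, with a further methoxy group on C8, and it shares the C4a–C8a bond with ring C. C5 can therefore start as an ester carbon on C4a, and C6–C7–C8 as a CH3–CO–CH(OMe) chain on C8a, of a monocyclic γ-pyrone in which the O1–C8a bond already exists.
4. Stereochemistry: the target has no stereocentre. The CH(OMe) carbon of the open precursor is racemic and ends as the aromatic carbon C8.

Key step: step 7

Assumption: the four purchased building blocks are taken as catalogue chemicals. Flavone numbering (O1, C2, C3, C4, C4a, C5 to C8, C8a) is used for the corresponding atoms of the monocyclic pyranones as well.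

**Route**

Step 1
Reactants: 1 1,2,3,4-tetramethoxybenzene
Product: 2 1-iodo-2,3,4,5-tetramethoxybenzene
Conditions: NIS (1.05 equiv), CF3CO2H (0.2 equiv), MeCN, 0 °C to rt
Reagents that add atoms: N-iodosuccinimide, O=C1CCC(=O)N1I
Why: Electrophilic aromatic iodination of an electron-rich arene whose two free positions are equivalent, so one regioisomer should form, and the iodide deactivates the ring towards a second substitution.

Step 2
Reactants: 2 1-iodo-2,3,4,5-tetramethoxybenzene; 3 propiolic acid (prop-2-ynoic acid)
Product: 4 3-(2,3,4,5-tetramethoxyphenyl)prop-2-ynoic acid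
Conditions: Pd(PPh3)4 (5 mol %), DBU (2.4 equiv), DMSO, rt to 35 °C; then 1 M HCl
Reagents that add atoms: none
Why: Copper-free Sonogashira coupling of an aryl iodide with propiolic acid as its amidinium carboxylate, which should take place at the alkyne C–H near room temperature, below the temperature at which the arylpropiolate would decarboxylate and couple again.

Step 3
Reactants: 4 3-(2,3,4,5-tetramethoxyphenyl)prop-2-ynoic acid
Product: 5 3-(2,3,4,5-tetramethoxyphenyl)prop-2-ynoyl chloride
Conditions: (COCl)2 (1.5 equiv), DMF (cat.), CH2Cl2, 0 °C to rt; evaporated and used crude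
Reagents that add atoms: oxalyl chloride, O=C(Cl)C(=O)Cl
Why: Acid chloride formation through the Vilsmeier-type chloroiminium catalyst under cold, neutral conditions, the usual way to arylpropioloyl chlorides, which should avoid addition of HCl across the triple bond.

Step 4
Reactants: 5 3-(2,3,4,5-tetramethoxyphenyl)prop-2-ynoyl chloride; 6 methyl 4-methoxy-3-oxobutanoate (methyl 4-methoxyacetoacetate)
Product: 7 methyl 2-(2-methoxyacetyl)-3-oxo-5-(2,3,4,5-tetramethoxyphenyl)pent-4-ynoate (expected as an enol tautomer)
Conditions: 6, MgCl2 (1.1 equiv), pyridine (2.2 equiv), CH2Cl2, 0 °C; then 5, 0 °C to rt; 1 M HCl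
Reagents that add atoms: none
Why: Rathke-type C-acylation of the magnesium chelate enolate of a β-keto ester by an acid chloride, in which chelation directs the acyl group to the central carbon and the soft enolate should attack the acyl carbon in preference to the alkyne terminus.

Step 5
Reactants: 7 methyl 2-(2-methoxyacetyl)-3-oxo-5-(2,3,4,5-tetramethoxyphenyl)pent-4-ynoate
Product: 8 methyl 2-(methoxymethyl)-4-oxo-6-(2,3,4,5-tetramethoxyphenyl)-4H-pyran-3-carboxylate
Conditions: TfOH (0.2 equiv), CH2Cl2, 0 °C to rt
Reagents that add atoms: none
Why: Acid-promoted 6-endo-dig oxa-Michael cyclization of the methoxyacetyl enol oxygen onto the ynone (the classical closure of 2-alkynoyl acetoacetates to 4-pyranone-3-carboxylates), with the electron-rich aryl group stabilizing positive charge at the alkyne terminus and so favouring the six-membered over the five-membered mode.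

Step 6
Reactants: 8 methyl 2-(methoxymethyl)-4-oxo-6-(2,3,4,5-tetramethoxyphenyl)-4H-pyran-3-carboxylate; 9 N-methoxy-N-methylacetamide
Product: 11 methyl 2-(1-methoxy-2-oxopropyl)-4-oxo-6-(2,3,4,5-tetramethoxyphenyl)-4H-pyran-3-carboxylate (racemic), via hemiaminal adduct 10 (not isolated)
Conditions: LiN(SiMe3)2 (2.0 equiv), THF, −78 °C; then 9 (1.5 equiv), −78 to 0 °C; AcOH, then water
Reagents that add atoms: none
Why: Lateral (vinylogous) deprotonation of the CH2OMe group, which is conjugated through the ring double bond with both the C4 carbonyl and the ester, followed by Claisen-type acylation of the lithium dienolate with the Weinreb amide; the chelated adduct 10 should hold until the quench, so the more acidic product does not meet base, and the new CH(OMe) centre is racemic.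

Step 7
Reactants: 11 methyl 2-(1-methoxy-2-oxopropyl)-4-oxo-6-(2,3,4,5-tetramethoxyphenyl)-4H-pyran-3-carboxylate
Product: 13 5,7-dihydroxy-8-methoxy-2-(2,3,4,5-tetramethoxyphenyl)-4H-chromen-4-one, via cyclic trione 12 (not isolated)
Conditions: LiN(SiMe3)2 (3.5 equiv), THF, −78 °C to rt; AcOH, then water
Reagents that add atoms: none
Why: Proposed new method: the first equivalent of amide base removes the C8–H, which is flanked by the C7 ketone and is vinylogous to the C4 carbonyl and the C5 ester, and further base metalates the C6 methyl, so that, as with β-diketone dianions, the terminal carbanion is the reactive site; C6 adds to the ester carbonyl C5, methoxide leaves, and trione 12 enolizes to the 5,7-dihydroxy arene, whose deprotonation in the flask should make the sequence irreversible. The closest known reaction type is the base-mediated Dieckmann aromatization of 2-(2-oxopropyl)benzoates to naphthalene-1,3-diols, together with the Claisen folding of polyketo esters to acylphloroglucinols; a 4-pyranone-3-carboxylate has not been used as the acceptor. Ring A (C4a–C5–C6–C7–C8–C8a) closes by a 6-(enolendo)-exo-trig acyl substitution that forms the C5–C6 bond. No stereocentre is created, since the racemic C8 of 11 and 12 becomes an aromatic carbon. The step needs attack at the ester carbon rather than conjugate addition at C2 or C8a with opening of the pyranone, which the non-nucleophilic base, the six-membered intramolecular geometry and the cis, coplanar placement of ester and keto chain on the C4a=C8a double bond should secure. The 8-methoxy (not 6-methoxy) pattern needs no control here because the O1–C8a bond is already in place.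

Step 8
Reactants: 13 5,7-dihydroxy-8-methoxy-2-(2,3,4,5-tetramethoxyphenyl)-4H-chromen-4-one
Product: 14 5-hydroxy-7,8-dimethoxy-2-(2,3,4,5-tetramethoxyphenyl)-4H-chromen-4-one
Conditions: Me2SO4 (1.05 equiv), K2CO3 (1.5 equiv), acetone, rt to 40 °C
Reagents that add atoms: dimethyl sulfate, COS(=O)(=O)OC
Why: Williamson O-methylation of the 7-hydroxyl, the more acidic phenol (para to the C4 carbonyl), while the 5-hydroxyl is held in a hydrogen bond to the C4 carbonyl and should stay free with one equivalent of electrophile under mild carbonate conditions.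

**Compound list**

1 | 1,2,3,4-tetramethoxybenzene | COc1ccc(OC)c(OC)c1OC | starting material
2 | 1-iodo-2,3,4,5-tetramethoxybenzene | COc1cc(I)c(OC)c(OC)c1OC | intermediate
3 | propiolic acid (prop-2-ynoic acid) | C#CC(=O)O | starting material
4 | 3-(2,3,4,5-tetramethoxyphenyl)prop-2-ynoic acid | COc1cc(C#CC(=O)O)c(OC)c(OC)c1OC | intermediate
5 | 3-(2,3,4,5-tetramethoxyphenyl)prop-2-ynoyl chloride | COc1cc(C#CC(=O)Cl)c(OC)c(OC)c1OC | intermediate
6 | methyl 4-methoxy-3-oxobutanoate | COCC(=O)CC(=O)OC | starting material
7 | methyl 2-(2-methoxyacetyl)-3-oxo-5-(2,3,4,5-tetramethoxyphenyl)pent-4-ynoate (drawn as the triketo form) | COCC(=O)C(C(=O)OC)C(=O)C#Cc1cc(OC)c(OC)c(OC)c1OC | intermediate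
8 | methyl 2-(methoxymethyl)-4-oxo-6-(2,3,4,5-tetramethoxyphenyl)-4H-pyran-3-carboxylate | COCc1oc(-c2cc(OC)c(OC)c(OC)c2OC)cc(=O)c1C(=O)OC | intermediate
9 | N-methoxy-N-methylacetamide | CC(=O)N(C)OC | starting material
10 | methyl 2-[2-hydroxy-1-methoxy-2-[methoxy(methyl)amino]propyl]-4-oxo-6-(2,3,4,5-tetramethoxyphenyl)-4H-pyran-3-carboxylate (hemiaminal adduct, present as its lithium chelate, not isolated) | COC(C(C)(O)N(C)OC)c1oc(-c2cc(OC)c(OC)c(OC)c2OC)cc(=O)c1C(=O)OC | intermediate
11 | methyl 2-(1-methoxy-2-oxopropyl)-4-oxo-6-(2,3,4,5-tetramethoxyphenyl)-4H-pyran-3-carboxylate (racemic) | COC(C(C)=O)c1oc(-c2cc(OC)c(OC)c(OC)c2OC)cc(=O)c1C(=O)OC | intermediate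
12 | 8-methoxy-2-(2,3,4,5-tetramethoxyphenyl)-6H-chromene-4,5,7(8H)-trione (cyclic trione, racemic, present as its enolate, not isolated) | COC1C(=O)CC(=O)c2c(=O)cc(-c3cc(OC)c(OC)c(OC)c3OC)oc21 | intermediate
13 | 5,7-dihydroxy-8-methoxy-2-(2,3,4,5-tetramethoxyphenyl)-4H-chromen-4-one | COc1cc(-c2cc(=O)c3c(O)cc(O)c(OC)c3o2)c(OC)c(OC)c1OC | intermediate
14 | 5-hydroxy-7,8-dimethoxy-2-(2,3,4,5-tetramethoxyphenyl)-4H-chromen-4-one | COc1cc(-c2cc(=O)c3c(O)cc(OC)c(OC)c3o2)c(OC)c(OC)c1OC | target

**Totals and risks**

Total step count: 8. Longest linear sequence: 8 steps (1 to 14).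

Steps most likely to fail:

1. Step 7 (proposed new method). The substrate may stop at the stabilized C8 anion without closing, or the methoxide that is set free may add to C2 of the pyranone and open ring C. The fallback uses known chemistry, sets out from iodide 2 and comes back to the route at target 14. Iodine–magnesium exchange of 2 with i-PrMgCl·LiCl in THF and quenching with DMF should give 2,3,4,5-tetramethoxybenzaldehyde F1. Claisen–Schmidt condensation of F1 with purchased 1-(2-hydroxy-3,4,6-trimethoxyphenyl)ethanone (KOH, EtOH, rt) should give (E)-1-(2-hydroxy-3,4,6-trimethoxyphenyl)-3-(2,3,4,5-tetramethoxyphenyl)prop-2-en-1-one F2. Oxidative cyclization of this 2′-hydroxychalcone with catalytic I2 in DMSO at 120 °C should give 5,7,8-trimethoxy-2-(2,3,4,5-tetramethoxyphenyl)-4H-chromen-4-one F3. BCl3 in CH2Cl2 at −78 to 0 °C should then cleave only the 5-methoxy group, which lies peri to the C4 carbonyl and is activated by chelation, to give 14. Ring A is bought in this variant instead of being built.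

2. Step 6. The doubly stabilized dienolate may add too slowly to the Weinreb amide, or the excess base may enolize and degrade the amide, so that 8 is recovered. The fallback sets out from 8 and comes back at 11, replacing the acylation by an aldol addition and an oxidation. The same lithium dienolate (LiN(SiMe3)2, THF, −78 °C) is added to acetaldehyde and quenched cold with AcOH, so that the lithium alkoxide cannot lactonize onto the neighbouring ester. This should give methyl 2-(2-hydroxy-1-methoxypropyl)-4-oxo-6-(2,3,4,5-tetramethoxyphenyl)-4H-pyran-3-carboxylate F4 as a mixture of diastereomers. Dess–Martin periodinane (NaHCO3, CH2Cl2, rt) should then oxidize it to 11.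

3. Step 2. Oxidative addition into the electron-rich, ortho-substituted iodide may be slow, and at the temperature then needed the arylpropiolate may decarboxylate and couple a second time to a diarylalkyne. The fallback sets out from 2 and comes back at 4, introducing the carboxyl group last. Sonogashira coupling of 2 with ethynyltrimethylsilane (PdCl2(PPh3)2, CuI, Et3N, 50 °C) should give trimethyl[(2,3,4,5-tetramethoxyphenyl)ethynyl]silane F5. Desilylation (K2CO3, MeOH, rt) should give 1-ethynyl-2,3,4,5-tetramethoxybenzene F6. Deprotonation with n-BuLi (THF, −78 °C), addition of CO2 and acidic work-up should then give 4.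

**Further compounds**

F1 | step 7 | 2,3,4,5-tetramethoxybenzaldehyde | COc1cc(C=O)c(OC)c(OC)c1OC
F2 | step 7 | (E)-1-(2-hydroxy-3,4,6-trimethoxyphenyl)-3-(2,3,4,5-tetramethoxyphenyl)prop-2-en-1-one | COc1cc(/C=C/C(=O)c2c(OC)cc(OC)c(OC)c2O)c(OC)c(OC)c1OC
F3 | step 7 | 5,7,8-trimethoxy-2-(2,3,4,5-tetramethoxyphenyl)-4H-chromen-4-one | COc1cc(-c2cc(=O)c3c(OC)cc(OC)c(OC)c3o2)c(OC)c(OC)c1OC
F4 | step 6 | methyl 2-(2-hydroxy-1-methoxypropyl)-4-oxo-6-(2,3,4,5-tetramethoxyphenyl)-4H-pyran-3-carboxylate (mixture of diastereomers) | COC(C(C)O)c1oc(-c2cc(OC)c(OC)c(OC)c2OC)cc(=O)c1C(=O)OC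
F5 | step 2 | trimethyl[(2,3,4,5-tetramethoxyphenyl)ethynyl]silane | COc1cc(C#C[Si](C)(C)C)c(OC)c(OC)c1OC
F6 | step 2 | 1-ethynyl-2,3,4,5-tetramethoxybenzene | COc1cc(C#C)c(OC)c(OC)c1OC
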